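**Retrosynthetic overview**
- Target ⇒ E-selective cross-metathesis at C13=C14 between a bicyclic 2-alkylacrolein and (R)-5-allyl-4-(hydroxymethyl)butenolide.
- Bicyclic acrolein ⇒ Pd formylation of a bicyclic enol triflate.
- Bicyclic enol triflate ⇒ catalyst-controlled, proton-initiated bicyclization of the acyclic enol triflate of (E,E)-farnesylacetone. Rings A and B close together (C4–C5 and C9–C10), C5/C10 are set, the electron-poor enol triflate stops the cascade, and the olefin is converged to Δ8(9).
- Allyl butenolide ⇒ asymmetric allylboration and relactonization of a γ-hydroxybutenolide obtained by singlet-oxygen oxidation of silylated 3-furanmethanol.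
- Ring order: decalin rings A and B first and simultaneously; the butenolide is made separately and joined last.

Assumption: farnesylacetone is bought as the pure (5E,9E) isomer, and the IDPi enantiomer used is the one giving the natural (5S,10S) series (the sense that converts homofarnesol into (−)-ambrox).

**Step 1**
Reactants: 1 (5E,9E)-6,10,14-trimethylpentadeca-5,9,13-trien-2-one (farnesylacetone)
Product: 3 (5E,9E)-6,10,14-trimethylpentadeca-1,5,9,13-tetraen-2-yl trifluoromethanesulfonate (acyclic enol triflate), via lithium enolate 2 (not isolated)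
Conditions: LDA (1.1 equiv), THF, −78 °C; PhNTf2 (1.1 equiv), −78 → 0 °C; aq. NH4Cl
Reagents that add atoms: N-phenylbis(trifluoromethanesulfonimide) O=S(=O)(N(c1ccccc1)S(=O)(=O)C(F)(F)F)C(F)(F)F
Why: Kinetic deprotonation of the methyl ketone at CH3 and O-sulfonylation of the less substituted lithium enolate (enol triflate formation) give the 2-triflyloxy-1-alkene without touching the E-trisubstituted olefins.

**Step 2**
Reactants: 3 acyclic enol triflate
Product: 6 4-[(4aS,8aS)-2,5,5,8a-tetramethyl-3,4,4a,5,6,7,8,8a-octahydronaphthalen-1-yl]but-1-en-2-yl trifluoromethanesulfonate (bicyclic Δ8(9) enol triflate), via Δ7 olefin isomer 4 (not isolated), via exocyclic olefin isomer 5 (not isolated)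
Conditions: chiral IDPi Brønsted acid (5 mol%), (CF3)3COH/CH2Cl2, −20 °C → rt; then telescoped: evaporate, I2 (5 mol%), PhH, 80 °C
Reagents that add atoms: none
Why: Proposed new method: enantioface-selective protonation of the terminal isopropylidene inside the confined chiral ion pair triggers a chair–chair cation–olefin bicyclization in which the E,E geometry gives the trans-decalin and the catalyst sets 5S,10S; the inductively deactivated enol triflate cannot capture the C8 cation, so the cascade ends by proton loss, and the kinetic olefins 4 and 5 are converged through the same C8 cation to the tetrasubstituted Δ8(9) olefin by iodine-mediated equilibration; the closest known reaction types are the IDPi-catalysed asymmetric polyene cyclization of homofarnesol to ambrox (O-terminated) and the I2/HI isomerization of labdane olefins to the 8(9)-ene.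

**Step 3**
Reactants: 6 bicyclic Δ8(9) enol triflate
Product: 7 2-methylidene-4-[(4aS,8aS)-2,5,5,8a-tetramethyl-3,4,4a,5,6,7,8,8a-octahydronaphthalen-1-yl]butanal
Conditions: Pd(OAc)2 (5 mol%), dppp (5 mol%), CO (1 atm), Et3SiH (slow addition), Et3N, DMF, 60 °C
Reagents that add atoms: carbon monoxide [C-]#[O+]
Why: Oxidative addition of Pd(0) into the vinyl C–OTf bond, CO insertion and hydride transfer from the silane (reductive carbonylation of a vinyl triflate) give the 2-alkylacrolein, while the hindered tetrasubstituted ring olefin is inert.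

**Step 4**
Reactants: 8 furan-3-ylmethanol
Product: 9 tert-butyl(furan-3-ylmethoxy)dimethylsilane
Conditions: TBSCl, imidazole, CH2Cl2, 0 °C → rt
Reagents that add atoms: tert-butyldimethylsilyl chloride CC(C)(C)[Si](C)(C)Cl
Why: Standard silylation of the primary alcohol makes the following polar intermediates soluble and keeps the hydroxyl from interfering with the boron chemistry.

**Step 5**
Reactants: 9 tert-butyl(furan-3-ylmethoxy)dimethylsilane
Product: 11 4-{[(tert-butyldimethylsilyl)oxy]methyl}-5-hydroxyfuran-2(5H)-one (racemic lactol), via furan endoperoxide 10 (not isolated)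
Conditions: O2, hν (visible), rose bengal (cat.), i-Pr2NEt, CH2Cl2, −78 °C → rt
Reagents that add atoms: dioxygen O=O
Why: [4+2] addition of singlet oxygen to the furan gives the endoperoxide, and the hindered amine removes the less hindered bridgehead hydrogen (Kornblum–DeLaMare fragmentation), which places the carbonyl remote from and the lactol carbon next to the substituted carbon.

**Step 6**
Reactants: 11 racemic lactol; 12 2-(prop-2-en-1-yl)-4,4,5,5-tetramethyl-1,3,2-dioxaborolane (allylboronic acid pinacol ester)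
Product: 15 (5R)-4-(hydroxymethyl)-5-(prop-2-en-1-yl)furan-2(5H)-one, via O-boryl hydroxy acid 13 (not isolated), via silyl butenolide 14 (not isolated)
Conditions: (R)-TRIP phosphoric acid (5 mol%), PhMe, −30 → 0 °C; then 1% HCl in MeOH, rt
Reagents that add atoms: none
Why: Chiral-phosphoric-acid-catalysed allylboration of the ring-opened (Z)-formyl acid tautomer through a closed chair transition state with Re-face allyl transfer (the sense this catalyst enantiomer gives with aryl and alkenyl aldehydes) sets the R carbinol, which lactonizes onto the cis carboxyl, and the acidic methanol removes the primary silyl ether in the same pot.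

**Step 7**
Reactants: 7 bicyclic 2-alkylacrolein; 15 (R)-allyl butenolide (2 equiv)
Product: 16 (2E)-4-[(2R)-3-(hydroxymethyl)-5-oxo-2,5-dihydrofuran-2-yl]-2-{2-[(4aS,8aS)-2,5,5,8a-tetramethyl-3,4,4a,5,6,7,8,8a-octahydronaphthalen-1-yl]ethyl}but-2-enal (target CNP0197865.2)
Conditions: Hoveyda–Grubbs II (10 mol%), 1,4-benzoquinone (20 mol%), CH2Cl2, 40 °C
Reagents that add atoms: none
Why: Olefin cross-metathesis between the terminal olefin of 15 and the 1,1-disubstituted electron-poor olefin of 7 (which cannot homodimerize) releases ethene and gives the trisubstituted enal as the thermodynamic E isomer, while the ring olefin and butenolide olefin are metathesis-inert and the neutral conditions preserve the epimerizable butenolide stereocentre.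

**Compound list**
1 | (5E,9E)-6,10,14-trimethylpentadeca-5,9,13-trien-2-one (farnesylacetone) | CC(=O)CC/C=C(\C)CC/C=C(\C)CCC=C(C)C | starting material
2 | lithium (5E,9E)-6,10,14-trimethylpentadeca-1,5,9,13-tetraen-2-olate | [Li+].[O-]C(=C)CC/C=C(\C)CC/C=C(\C)CCC=C(C)C | intermediate
3 | (5E,9E)-6,10,14-trimethylpentadeca-1,5,9,13-tetraen-2-yl trifluoromethanesulfonate | C=C(OS(=O)(=O)C(F)(F)F)CC/C=C(\C)CC/C=C(\C)CCC=C(C)C | intermediate
4 | 4-[(1S,4aS,8aS)-2,5,5,8a-tetramethyl-1,4,4a,5,6,7,8,8a-octahydronaphthalen-1-yl]but-1-en-2-yl trifluoromethanesulfonate (Δ7 isomer) | CC1=CC[C@H]2C(C)(C)CCC[C@]2(C)[C@H]1CCC(=C)OS(=O)(=O)C(F)(F)F | intermediate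
5 | 4-[(1S,4aS,8aS)-5,5,8a-trimethyl-2-methylidenedecahydronaphthalen-1-yl]but-1-en-2-yl trifluoromethanesulfonate (exocyclic isomer) | C=C1CC[C@H]2C(C)(C)CCC[C@]2(C)[C@H]1CCC(=C)OS(=O)(=O)C(F)(F)F | intermediate
6 | 4-[(4aS,8aS)-2,5,5,8a-tetramethyl-3,4,4a,5,6,7,8,8a-octahydronaphthalen-1-yl]but-1-en-2-yl trifluoromethanesulfonate | CC1=C(CCC(=C)OS(=O)(=O)C(F)(F)F)[C@@]2(C)CCCC(C)(C)[C@@H]2CC1 | intermediate
7 | 2-methylidene-4-[(4aS,8aS)-2,5,5,8a-tetramethyl-3,4,4a,5,6,7,8,8a-octahydronaphthalen-1-yl]butanal | CC1=C(CCC(=C)C=O)[C@@]2(C)CCCC(C)(C)[C@@H]2CC1 | intermediate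
8 | furan-3-ylmethanol | OCc1ccoc1 | starting material
9 | tert-butyl(furan-3-ylmethoxy)dimethylsilane | CC(C)(C)[Si](C)(C)OCc1ccoc1 | intermediate
10 | 5-{[(tert-butyldimethylsilyl)oxy]methyl}-2,3,7-trioxabicyclo[2.2.1]hept-5-ene (racemic endoperoxide) | CC(C)(C)[Si](C)(C)OCC1=CC2OOC1O2 | intermediate
11 | 4-{[(tert-butyldimethylsilyl)oxy]methyl}-5-hydroxyfuran-2(5H)-one (racemic) | CC(C)(C)[Si](C)(C)OCC1=CC(=O)OC1O | intermediate
12 | 2-(prop-2-en-1-yl)-4,4,5,5-tetramethyl-1,3,2-dioxaborolane | C=CCB1OC(C)(C)C(C)(C)O1 | starting material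
13 | (2Z,4R)-3-{[(tert-butyldimethylsilyl)oxy]methyl}-4-[(4,4,5,5-tetramethyl-1,3,2-dioxaborolan-2-yl)oxy]hepta-2,6-dienoic acid | C=CC[C@@H](OB1OC(C)(C)C(C)(C)O1)/C(CO[Si](C)(C)C(C)(C)C)=C\C(=O)O | intermediate
14 | (5R)-4-{[(tert-butyldimethylsilyl)oxy]methyl}-5-(prop-2-en-1-yl)furan-2(5H)-one | C=CC[C@H]1OC(=O)C=C1CO[Si](C)(C)C(C)(C)C | intermediate
15 | (5R)-4-(hydroxymethyl)-5-(prop-2-en-1-yl)furan-2(5H)-one | C=CC[C@H]1OC(=O)C=C1CO | intermediate
16 | (2E)-4-[(2R)-3-(hydroxymethyl)-5-oxo-2,5-dihydrofuran-2-yl]-2-{2-[(4aS,8aS)-2,5,5,8a-tetramethyl-3,4,4a,5,6,7,8,8a-octahydronaphthalen-1-yl]ethyl}but-2-enal | CC1=C(CC/C(C=O)=C\C[C@H]2OC(=O)C=C2CO)[C@@]2(C)CCCC(C)(C)[C@@H]2CC1 | target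

**Totals**
Total step count: 7. Longest linear sequence: 4 steps (1 → 3 → 6 → 7 → 16, or 8 → 9 → 11 → 15 → 16).

**Steps most likely to fail, with fallbacks**

Step 2 (asymmetric bicyclization with olefin convergence). The risks are incomplete cyclization, low ee without a terminating nucleophile, and poor convergence to the Δ8(9) olefin. The fallback sets out from 1 and returns at 6, and changes the terminating event. Ketone 1 is cyclized with the same chiral acid so that the carbonyl oxygen captures the C8 cation, giving the tricyclic enol ether sclareol oxide F1. Aqueous HCl/THF opens the enol ether to 8α-hydroxy-14,15-dinorlabdan-13-one F2. Kinetic enol triflation (2.2 equiv LDA, PhNTf2) gives the hydroxy enol triflate F3, which no longer has a ketone that could re-close. I2 in refluxing benzene then dehydrates the tertiary alcohol and equilibrates the olefins to 6.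

Step 3 (reductive carbonylation to a 2-alkylacrolein). The risks are conjugate reduction or oligomerization of the product under Pd–H/silane. The fallback sets out from 6 and returns at 7. Stille coupling of 6 with (tributylstannyl)methanol (Pd(PPh3)4, LiCl, dioxane, 90 °C) gives the allylic alcohol 2-methylidene-4-[(4aS,8aS)-2,5,5,8a-tetramethyl-3,4,4a,5,6,7,8,8a-octahydronaphthalen-1-yl]butan-1-ol F4. MnO2 in CH2Cl2 oxidizes it to 7 under neutral, non-reducing conditions.

Step 6 (catalytic asymmetric allylboration of the pseudo-acid lactol). The risks are the low concentration of open aldehyde and a background reaction promoted by the substrate's own carboxylic acid that erodes ee. The fallback sets out from 11 and returns at 15, and uses reagent control on the open-chain ester. TMSCHN2 (MeOH/PhMe, 0 °C) gives methyl (2Z)-4-[(tert-butyldimethylsilyl)oxy]-3-formylbut-2-enoate F5. Brown allylation with (+)-Ipc2B(allyl) (from (−)-α-pinene; Et2O, −78 °C; Re-face attack) gives methyl (2Z,4R)-3-{[(tert-butyldimethylsilyl)oxy]methyl}-4-hydroxyhepta-2,6-dienoate F6. HCl/MeOH lactonizes and desilylates F6 to 15.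

**Further compounds**
F1 | step 2 | sclareol oxide (8α,13-epoxy-14,15-dinorlabd-12-ene) | CC1=CC[C@H]2[C@](C)(O1)CC[C@H]1C(C)(C)CCC[C@]21C
F2 | step 2 | 4-[(1R,2R,4aS,8aS)-2-hydroxy-2,5,5,8a-tetramethyldecahydronaphthalen-1-yl]butan-2-one | CC(=O)CC[C@H]1[C@](C)(O)CC[C@H]2C(C)(C)CCC[C@]12C
F3 | step 2 | 4-[(1R,2R,4aS,8aS)-2-hydroxy-2,5,5,8a-tetramethyldecahydronaphthalen-1-yl]but-1-en-2-yl trifluoromethanesulfonate | C=C(OS(=O)(=O)C(F)(F)F)CC[C@H]1[C@](C)(O)CC[C@H]2C(C)(C)CCC[C@]12C
F4 | step 3 | 2-methylidene-4-[(4aS,8aS)-2,5,5,8a-tetramethyl-3,4,4a,5,6,7,8,8a-octahydronaphthalen-1-yl]butan-1-ol | CC1=C(CCC(=C)CO)[C@@]2(C)CCCC(C)(C)[C@@H]2CC1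
F5 | step 6 | methyl (2Z)-4-[(tert-butyldimethylsilyl)oxy]-3-formylbut-2-enoate | COC(=O)/C=C(\C=O)CO[Si](C)(C)C(C)(C)C
F6 | step 6 | methyl (2Z,4R)-3-{[(tert-butyldimethylsilyl)oxy]methyl}-4-hydroxyhepta-2,6-dienoate | C=CC[C@@H](O)/C(CO[Si](C)(C)C(C)(C)C)=C\C(=O)OC
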